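**Retrosynthetic overview**
- Feature: in the tetrahydrofuran ring (O1, C2 with the trimethoxyphenyl group, C3 with C3a = CH2OH, C4 with the benzylic carbon C4a, C5), C5 is an unsubstituted CH2 between O1 and C4. O1–C5 and C5–C4 are therefore cut together: C5 becomes carbon monoxide, C4≡C4a an aryl alkyne, O1 a homopropargylic hydroxyl.
- The only ring is formed once, in the key step, as the E-α-benzylidene-γ-butyrolactone ([4+1], 5-exo-dig). C4 is then set by hydrogenation anti to the C3 arm, and the lactone is taken to the tetrahydrofuran by reduction, primary tosylation with O1–C5 re-closure, and desilylation.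
- The anti alkynol (C2 and C3) comes from C2–C3 bond formation between a chiral allenylzinc (from a propargylic mesylate) and 3,4,5-trimethoxybenzaldehyde.
- The mesylate comes from asymmetric transfer hydrogenation of the ynone made from 3,4-dimethoxyphenylacetylene and a silyloxy Weinreb amide.

Key step: step 5

Remark on numbering: the ring labels O1, C2, C3, C3a, C4, C4a and C5 of the target are used for the corresponding atoms of all intermediates; the target is (2R,3S,4S), 2,3-trans and 3,4-cis.
Assumption: in the transfer hydrogenation of step 2 the alkynyl group is taken to act as the π-substituent, as in alkyl alkynyl ketones; the carbinol configuration is to be confirmed (Mosher esters) before the material is carried on.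

Step 1
Reactants: 1 4-ethynyl-1,2-dimethoxybenzene; 2 2-(tert-butyldimethylsilyloxy)-N-methoxy-N-methylacetamide
Product: 5 1-(tert-butyldimethylsilyloxy)-4-(3,4-dimethoxyphenyl)but-3-yn-2-one, via lithium acetylide 3 (not isolated), via tetrahedral lithium adduct 4 (not isolated)
Conditions: n-BuLi, THF, −78 °C; then 2, −78 → 0 °C; aq NH4Cl
Reagents that add atoms: n-butyllithium, [Li]CCCC (lithium kept only in 3 and 4)
Why: Weinreb ketone synthesis, in which the lithium acetylide adds once to the N-methoxy-N-methylamide and the chelated adduct collapses to the ynone only on work-up, so over-addition is avoided and no stereocentre is involved.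

Step 2
Reactants: 5 1-(tert-butyldimethylsilyloxy)-4-(3,4-dimethoxyphenyl)but-3-yn-2-one
Product: 6 (R)-1-(tert-butyldimethylsilyloxy)-4-(3,4-dimethoxyphenyl)but-3-yn-2-ol
Conditions: RuCl(p-cymene)[(S,S)-TsDPEN] (1 mol %), i-PrOH, rt
Reagents that add atoms: none
Why: Noyori asymmetric transfer hydrogenation of an ynone, in which the alkynyl group takes the π-substituent position of the Ru–H/N–H transition state so that the (S,S)-catalyst should give the R carbinol (R because CH2OSi outranks alkynyl), the future C3 stereochemical information.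

Step 3
Reactants: 6 (R)-1-(tert-butyldimethylsilyloxy)-4-(3,4-dimethoxyphenyl)but-3-yn-2-ol
Product: 7 (R)-1-(tert-butyldimethylsilyloxy)-4-(3,4-dimethoxyphenyl)but-3-yn-2-yl methanesulfonate
Conditions: MsCl, Et3N, CH2Cl2, −78 → 0 °C; used without chromatography
Reagents that add atoms: methanesulfonyl chloride, CS(=O)(=O)Cl
Why: O-sulfonylation of a secondary propargylic alcohol, which does not touch the C–O bond and so keeps the R configuration.

Step 4
Reactants: 7 (R)-1-(tert-butyldimethylsilyloxy)-4-(3,4-dimethoxyphenyl)but-3-yn-2-yl methanesulfonate; 8 3,4,5-trimethoxybenzaldehyde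
Product: 10 (1R,2S)-2-[(tert-butyldimethylsilyloxy)methyl]-4-(3,4-dimethoxyphenyl)-1-(3,4,5-trimethoxyphenyl)but-3-yn-1-ol (anti), via allenylzinc 9 (not isolated)
Conditions: Pd(OAc)2 (5 mol %), PPh3 (5 mol %), Et2Zn (3 equiv), THF, −78 → −20 °C; aq NH4Cl
Reagents that add atoms: diethylzinc, CC[Zn]CC (ethylzinc kept only in 9)
Why: Marshall propargylation, in which zerovalent palladium displaces the mesylate anti-SN2′, transmetalation to zinc with retention gives the (aR)-allenylzinc, and its SE2′ addition to the aldehyde through a cyclic six-membered transition state with the aldehyde aryl group away from the CH2OSi arm sets C3 (net inversion of the mesylate carbon) and the anti carbinol C2.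

Step 5
Reactants: 10 (1R,2S)-2-[(tert-butyldimethylsilyloxy)methyl]-4-(3,4-dimethoxyphenyl)-1-(3,4,5-trimethoxyphenyl)but-3-yn-1-ol; 11 carbon monoxide
Product: 12 (3E,4S,5R)-4-[(tert-butyldimethylsilyloxy)methyl]-3-(3,4-dimethoxybenzylidene)-5-(3,4,5-trimethoxyphenyl)dihydrofuran-2(3H)-one
Conditions: PdCl2(PPh3)2 (10 mol %), SnCl2 (10 mol %), CO (8 atm), MeCN, 75 °C
Reagents that add atoms: carbon monoxide (11), [C-]#[O+]
Why: Cyclocarbonylation: the C2 hydroxyl (future O1) and CO give an alkoxycarbonyl–palladium chloride on divalent palladium (assisted by the Pd–SnCl3 unit), the tethered alkyne inserts syn into the Pd–acyl bond to form C5–C4 with palladium on C4a, and protonolysis of the vinyl–palladium bond by the HCl set free releases the E-benzylidene lactone and returns the catalyst. The closest known reaction type is the PdCl2/SnCl2/phosphine-catalysed cyclocarbonylation of 3-butyn-1-ols to α-alkylidene-γ-butyrolactones, applied here to an internal aryl alkyne. The lactone ring (O1, C2, C3, C4, C5) closes 5-exo-dig, because syn insertion in the 6-endo sense would require a trans double bond inside a six-membered ring. No stereocentre is formed: C2 and C3 are carried through because none of their bonds is broken, and the E geometry follows from syn addition and retentive protonolysis. The step needs selectivity for O1 over the C3a oxygen, which is also homopropargylic, and for alkoxycarbonylation over direct 5-endo oxypalladation of the alkyne; the silyl ether on C3a secures the first, and the phosphine-ligated, weakly π-acidic catalyst under CO pressure should secure the second.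

Step 6
Reactants: 12 (3E,4S,5R)-4-[(tert-butyldimethylsilyloxy)methyl]-3-(3,4-dimethoxybenzylidene)-5-(3,4,5-trimethoxyphenyl)dihydrofuran-2(3H)-one
Product: 13 (3S,4S,5R)-4-[(tert-butyldimethylsilyloxy)methyl]-3-(3,4-dimethoxybenzyl)-5-(3,4,5-trimethoxyphenyl)dihydrofuran-2(3H)-one
Conditions: H2 (3 atm), 5% Rh/Al2O3, EtOAc, rt
Reagents that add atoms: none
Why: Heterogeneous syn hydrogenation of the exocyclic enoate, in which allylic 1,3-strain with the E-aryl group pushes the C3 CH2OSi arm pseudo-axial so that hydrogen should be delivered to the opposite face, setting C4 with the benzyl group cis to that arm, while Rh on Al2O3 is chosen to spare the benzylic C2–O bond.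

Step 7
Reactants: 13 (3S,4S,5R)-4-[(tert-butyldimethylsilyloxy)methyl]-3-(3,4-dimethoxybenzyl)-5-(3,4,5-trimethoxyphenyl)dihydrofuran-2(3H)-one
Product: 14 (1R,2S,3S)-2-[(tert-butyldimethylsilyloxy)methyl]-3-(3,4-dimethoxybenzyl)-1-(3,4,5-trimethoxyphenyl)butane-1,4-diol
Conditions: LiAlH4, THF, −10 → 0 °C; H2O, aq NaOH work-up
Reagents that add atoms: none
Why: Hydride reduction of a lactone to the 1,4-diol, fast enough at 0 °C that the α-stereocentre (C4) should not epimerise and the silyl ether should survive.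

Step 8
Reactants: 14 (1R,2S,3S)-2-[(tert-butyldimethylsilyloxy)methyl]-3-(3,4-dimethoxybenzyl)-1-(3,4,5-trimethoxyphenyl)butane-1,4-diol
Product: 16 tert-butyl{[(2R,3S,4S)-4-(3,4-dimethoxybenzyl)-2-(3,4,5-trimethoxyphenyl)tetrahydrofuran-3-yl]methoxy}dimethylsilane, via primary tosylate 15 (not isolated)
Conditions: TsCl (1.1 equiv), Et3N, DMAP (cat.), CH2Cl2, 0 °C; then NaH, THF, 0 °C → rt
Reagents that add atoms: p-toluenesulfonyl chloride, Cc1ccc(cc1)S(=O)(=O)Cl (tosyl group kept only in 15)
Why: Selective sulfonylation of the primary hydroxyl followed by intramolecular Williamson etherification (5-exo-tet) by the benzylic alkoxide, which forms O1–C5 without breaking the C2–O bond and therefore retains C2.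

Step 9
Reactants: 16 tert-butyl{[(2R,3S,4S)-4-(3,4-dimethoxybenzyl)-2-(3,4,5-trimethoxyphenyl)tetrahydrofuran-3-yl]methoxy}dimethylsilane
Product: 17 [(2R,3S,4S)-4-(3,4-dimethoxybenzyl)-2-(3,4,5-trimethoxyphenyl)tetrahydrofuran-3-yl]methanol (target)
Conditions: Bu4NF, THF, 0 °C → rt
Reagents that add atoms: none
Why: Fluoride-mediated cleavage of the silyl ether, which leaves the three stereocentres and the aryl methyl ethers untouched.

**Compound list**
1 | 4-ethynyl-1,2-dimethoxybenzene | C#Cc1ccc(OC)c(OC)c1 | starting material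
2 | 2-(tert-butyldimethylsilyloxy)-N-methoxy-N-methylacetamide | CON(C)C(=O)CO[Si](C)(C)C(C)(C)C | starting material
3 | lithium (3,4-dimethoxyphenyl)acetylide | [Li]C#Cc1ccc(OC)c(OC)c1 | intermediate
4 | lithium 1-(tert-butyldimethylsilyloxy)-4-(3,4-dimethoxyphenyl)-2-[methoxy(methyl)amino]but-3-yn-2-olate (tetrahedral adduct, racemic) | CON(C)C(O[Li])(CO[Si](C)(C)C(C)(C)C)C#Cc1ccc(OC)c(OC)c1 | intermediate
5 | 1-(tert-butyldimethylsilyloxy)-4-(3,4-dimethoxyphenyl)but-3-yn-2-one | O=C(CO[Si](C)(C)C(C)(C)C)C#Cc1ccc(OC)c(OC)c1 | intermediate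
6 | (R)-1-(tert-butyldimethylsilyloxy)-4-(3,4-dimethoxyphenyl)but-3-yn-2-ol | O[C@@H](CO[Si](C)(C)C(C)(C)C)C#Cc1ccc(OC)c(OC)c1 | intermediate
7 | (R)-1-(tert-butyldimethylsilyloxy)-4-(3,4-dimethoxyphenyl)but-3-yn-2-yl methanesulfonate | CS(=O)(=O)O[C@@H](CO[Si](C)(C)C(C)(C)C)C#Cc1ccc(OC)c(OC)c1 | intermediate
8 | 3,4,5-trimethoxybenzaldehyde | COc1cc(C=O)cc(OC)c1OC | starting material
9 | (aR)-[4-(tert-butyldimethylsilyloxy)-1-(3,4-dimethoxyphenyl)buta-1,2-dien-1-yl](ethyl)zinc | CC[Zn]C(c1ccc(OC)c(OC)c1)=[C@]=C([H])CO[Si](C)(C)C(C)(C)C | intermediate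
10 | (1R,2S)-2-[(tert-butyldimethylsilyloxy)methyl]-4-(3,4-dimethoxyphenyl)-1-(3,4,5-trimethoxyphenyl)but-3-yn-1-ol (anti) | O[C@@H](c1cc(OC)c(OC)c(OC)c1)[C@H](CO[Si](C)(C)C(C)(C)C)C#Cc1ccc(OC)c(OC)c1 | intermediate
11 | carbon monoxide | [C-]#[O+] | starting material
12 | (3E,4S,5R)-4-[(tert-butyldimethylsilyloxy)methyl]-3-(3,4-dimethoxybenzylidene)-5-(3,4,5-trimethoxyphenyl)dihydrofuran-2(3H)-one | O=C1O[C@@H](c2cc(OC)c(OC)c(OC)c2)[C@H](CO[Si](C)(C)C(C)(C)C)/C1=C\c1ccc(OC)c(OC)c1 | intermediate
13 | (3S,4S,5R)-4-[(tert-butyldimethylsilyloxy)methyl]-3-(3,4-dimethoxybenzyl)-5-(3,4,5-trimethoxyphenyl)dihydrofuran-2(3H)-one | O=C1O[C@@H](c2cc(OC)c(OC)c(OC)c2)[C@H](CO[Si](C)(C)C(C)(C)C)[C@@H]1Cc1ccc(OC)c(OC)c1 | intermediate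
14 | (1R,2S,3S)-2-[(tert-butyldimethylsilyloxy)methyl]-3-(3,4-dimethoxybenzyl)-1-(3,4,5-trimethoxyphenyl)butane-1,4-diol | OC[C@@H](Cc1ccc(OC)c(OC)c1)[C@@H](CO[Si](C)(C)C(C)(C)C)[C@@H](O)c1cc(OC)c(OC)c(OC)c1 | intermediate
15 | (2S,3S,4R)-3-[(tert-butyldimethylsilyloxy)methyl]-2-(3,4-dimethoxybenzyl)-4-hydroxy-4-(3,4,5-trimethoxyphenyl)butyl 4-methylbenzenesulfonate | Cc1ccc(cc1)S(=O)(=O)OC[C@@H](Cc1ccc(OC)c(OC)c1)[C@@H](CO[Si](C)(C)C(C)(C)C)[C@@H](O)c1cc(OC)c(OC)c(OC)c1 | intermediate
16 | tert-butyl{[(2R,3S,4S)-4-(3,4-dimethoxybenzyl)-2-(3,4,5-trimethoxyphenyl)tetrahydrofuran-3-yl]methoxy}dimethylsilane | COc1ccc(C[C@@H]2CO[C@@H](c3cc(OC)c(OC)c(OC)c3)[C@@H]2CO[Si](C)(C)C(C)(C)C)cc1OC | intermediate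
17 | [(2R,3S,4S)-4-(3,4-dimethoxybenzyl)-2-(3,4,5-trimethoxyphenyl)tetrahydrofuran-3-yl]methanol (CNP0107562.1) | COc1ccc(C[C@@H]2CO[C@@H](c3cc(OC)c(OC)c(OC)c3)[C@@H]2CO)cc1OC | target

**Step count**
Total: 9 steps. Longest linear sequence: 9 steps (1 to 17).

**Steps most likely to fail**

Step 5 (key step). The alkyne of 10 is internal and conjugated to an electron-rich arene, so insertion into the alkoxycarbonyl–palladium bond may be slower than competing processes. These are direct 5-endo attack of the hydroxyl on the palladium-activated alkyne, and slow turnover with acid-promoted loss of the silyl ether at 75 °C, which would let the C3a oxygen compete for ring closure. The fallback sets out from 10 and returns at 12, and it builds C5–C4 before O1–C5 with CO2 as the one-carbon source. Ni(cod)2 (zerovalent nickel, 5 mol %), CsF, Et2Zn (3 equiv) and CO2 (1 atm) in MeCN at 60 °C should add H and CO2 syn across the aryl alkyne. The carboxyl should go to C4, the carbon remote from the arene, as is usual for aryl alkyl alkynes and reinforced by the zinc alkoxide of O1. This gives (2E,3S,4R)-3-[(tert-butyldimethylsilyloxy)methyl]-2-(3,4-dimethoxybenzylidene)-4-hydroxy-4-(3,4,5-trimethoxyphenyl)butanoic acid F1. Lactonisation of F1 (on acidification, otherwise EDC·HCl, DMAP, CH2Cl2) then closes O1–C5 and gives 12.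

Step 6. Hydrogen may be delivered to the wrong face, because the C2 aryl group lies on the face that has to be attacked. The benzylic acyloxy C2–O bond may also undergo hydrogenolysis, or the alkene may migrate into the ring and erase C3. The fallback sets out from 12 and returns at 16, moving the alkene reduction to the tetrahydrofuran stage. There the benzylic C–O bond is an ether, and 4-benzylidene-3-(oxymethyl)-2-aryltetrahydrofurans are known to take up hydrogen anti to the C3 arm. i-Bu2AlH (CH2Cl2, −78 → 0 °C) should reduce the enoate 1,2 to (1R,2S,3E)-2-[(tert-butyldimethylsilyloxy)methyl]-3-(3,4-dimethoxybenzylidene)-1-(3,4,5-trimethoxyphenyl)butane-1,4-diol F2. TsCl, Et3N and DMAP should then give (2E,3S,4R)-3-[(tert-butyldimethylsilyloxy)methyl]-2-(3,4-dimethoxybenzylidene)-4-hydroxy-4-(3,4,5-trimethoxyphenyl)butyl 4-methylbenzenesulfonate F3. NaH in THF closes F3 to (2R,3S,4E)-3-[(tert-butyldimethylsilyloxy)methyl]-4-(3,4-dimethoxybenzylidene)-2-(3,4,5-trimethoxyphenyl)tetrahydrofuran F4. Hydrogenation of F4 (H2, 5% Rh/Al2O3, EtOAc) should give 16.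

Step 4. Anti selectivity may erode through open or boat transition states with an aromatic aldehyde. Chirality transfer may be incomplete if the aryl-substituted allenylzinc racemises, and the organozinc may decay by 1,4-elimination of silanolate. The fallback sets out from 6 and returns at 10, replacing the transient zinc reagent by an isolable, configurationally stable boron reagent. ClCO2Me and pyridine (CH2Cl2, 0 °C) should give (R)-1-(tert-butyldimethylsilyloxy)-4-(3,4-dimethoxyphenyl)but-3-yn-2-yl methyl carbonate F5. Copper-catalysed anti-SN2′ borylation (B2pin2, CuCl, NaO-t-Bu, Xantphos, THF, rt) should then give (aS)-2-[4-(tert-butyldimethylsilyloxy)-1-(3,4-dimethoxyphenyl)buta-1,2-dien-1-yl]-4,4,5,5-tetramethyl-1,3,2-dioxaborolane F6. Thermal addition of F6 to aldehyde 8 (toluene, rt → 50 °C) through a closed chair transition state, followed by aqueous work-up, should give 10 with the same sense of induction as the zinc route.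

Further compounds
F1 | step 5 | (2E,3S,4R)-3-[(tert-butyldimethylsilyloxy)methyl]-2-(3,4-dimethoxybenzylidene)-4-hydroxy-4-(3,4,5-trimethoxyphenyl)butanoic acid | O[C@@H](c1cc(OC)c(OC)c(OC)c1)[C@H](CO[Si](C)(C)C(C)(C)C)/C(C(=O)O)=C\c1ccc(OC)c(OC)c1
F2 | step 6 | (1R,2S,3E)-2-[(tert-butyldimethylsilyloxy)methyl]-3-(3,4-dimethoxybenzylidene)-1-(3,4,5-trimethoxyphenyl)butane-1,4-diol | O[C@@H](c1cc(OC)c(OC)c(OC)c1)[C@H](CO[Si](C)(C)C(C)(C)C)/C(CO)=C\c1ccc(OC)c(OC)c1
F3 | step 6 | (2E,3S,4R)-3-[(tert-butyldimethylsilyloxy)methyl]-2-(3,4-dimethoxybenzylidene)-4-hydroxy-4-(3,4,5-trimethoxyphenyl)butyl 4-methylbenzenesulfonate | O[C@@H](c1cc(OC)c(OC)c(OC)c1)[C@H](CO[Si](C)(C)C(C)(C)C)/C(COS(=O)(=O)c1ccc(C)cc1)=C\c1ccc(OC)c(OC)c1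
F4 | step 6 | (2R,3S,4E)-3-[(tert-butyldimethylsilyloxy)methyl]-4-(3,4-dimethoxybenzylidene)-2-(3,4,5-trimethoxyphenyl)tetrahydrofuran | C1O[C@@H](c2cc(OC)c(OC)c(OC)c2)[C@H](CO[Si](C)(C)C(C)(C)C)/C1=C\c1ccc(OC)c(OC)c1
F5 | step 4 | (R)-1-(tert-butyldimethylsilyloxy)-4-(3,4-dimethoxyphenyl)but-3-yn-2-yl methyl carbonate | COC(=O)O[C@@H](CO[Si](C)(C)C(C)(C)C)C#Cc1ccc(OC)c(OC)c1
F6 | step 4 | (aS)-2-[4-(tert-butyldimethylsilyloxy)-1-(3,4-dimethoxyphenyl)buta-1,2-dien-1-yl]-4,4,5,5-tetramethyl-1,3,2-dioxaborolane | CC1(C)OB(OC1(C)C)C(c1ccc(OC)c(OC)c1)=[C@]=C([H])CO[Si](C)(C)C(C)(C)C
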